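Tetralin numbering is used throughout, for the target and for every precursor.

## Analysis of the target

Target 27 is a 1-aryltetralin cyclolignan: C1 carries the 4-hydroxy-3-methoxyphenyl ring (ring C), C2 and C3 carry the hydroxymethyl carbons C9 and C10, C4 is a methylene, and C4a and C8a join the saturated ring B to the benzene ring A, which has H at C5, OMe at C6 and OH at C7 and C8. C1, C2 and C3 are contiguous stereocentres of configuration (1S,2R,3R), so the aryl group is trans to C9 and C9 is trans to C10. The sensitive groups are the C7/C8 catechol (air oxidation to an ortho-quinone), the ring C phenol, and C1, which is doubly benzylic and para to the C6 methoxy group and therefore ionises readily in acid; the free hydroxyls are thus best released last, under neutral reducing conditions. The main difficulty is the unsymmetrical ring A: a chain on C4a that closes ring B by electrophilic attack must choose between C8a and C5, and both are para to an alkoxy group. In addition, the C8 oxygen is peri to C1, and the C2/C3 unit has no ring heteroatom that could relay absolute configuration. The strategy rests on one feature: C8a is flanked by the oxygen-bearing C8, whereas C4a is flanked by C5–H, so an aryne spanning C4a and C8a is a 3-alkoxyaryne with two electronically distinct termini, in which a carbon nucleophile should go to C4a and the aryl anion should develop at C8a. The trans C2/C3 unit with its two one-carbon arms is the skeleton of a fumarate.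

## Retrosynthetic reasoning

**27 from 26.** The four O–benzyl bonds are cut last. All four hydroxyls that must be masked (C7, C8, C9, C10) carry the same group, so one hydrogenolysis releases the air-sensitive catechol in the final step without acid, base or oxidant.

**26 from 24 and 25.** The C1–aryl bond is cut. C1 is para to the C6 methoxy group and ortho to the C8 oxygen, so alcohol 24 ionises easily. Phenol 25 reacts para to its hydroxyl, and the C2 substituent next to the cation directs attack to the opposite face. Ring C is thus attached late, its phenol needs no protection, and C1 is set by substrate control.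

**24 from 23 from 22.** These are adjustments, not skeletal cuts. The C4 sulfonyl group and the C1 carbonyl of 22 are the two functions the ring-forming step leaves behind. The ketone is reduced to alcohol 23, which later serves as the leaving group at C1, and the sulfone is then removed reductively to give 24. Reduction comes first so that no aryl ketone is exposed to electron-transfer conditions.

**22 from 11 and 19 (through 20 and 21).** Both bonds from ring A to ring B, C4–C4a and C1–C8a, are cut, and C1 is reconnected to C4. This returns the four-membered β-keto sulfone 11 and aryne 20, which is released from silyl triflate 19. The cut is made here because it forms both aryl–alkyl bonds in one operation and fixes the regiochemistry on ring A through the C8 oxygen rather than through an electrophilic closure. C2 and C3 pass through as spectators. The forward reaction must add the C4 carbanion to C4a, let the C8a anion add to the carbonyl group (alkoxide 21), and fragment the old C1–C4 bond.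

**11 from 10 from 8 (through 9).** The C4–S bond is cut. Sulfur is introduced on the less substituted α-carbon of 8 through silyl enol ether 9, and sulfide 10 is then oxidised. The oxidant must not be a peracid, because a cyclobutanone would undergo Baeyer–Villiger oxidation.

**8 from 7, 6 and 5; 5 from 3 and 4; 3 from 1 and 2.** The cyclobutane bonds C1–C2 and C3–C4 are cut in a [2+2] sense, back to fumarate 3 and ketene acetal 4. The alkene geometry of 3 gives the trans relationship, and its menthyl esters, put on by esterifying 1 with two molecules of 2, give the absolute configuration. Ester reduction (6), benzylation (7) and ketal hydrolysis convert 5 into 8.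

**19 from 16, 15, 13 and 12.** The C–Si and O–S bonds of 19 are cut back to ortho-bromophenol 16 (silyl migration from oxygen to carbon through 17 and 18, then triflation). The bromine is placed ortho to the hydroxyl of phenol 15, and that hydroxyl comes from the aldehyde of 13 by oxidative aryl migration through formate 14. Aldehyde 12 already has the full oxygenation pattern of ring A.

## Alternatives that were turned down

**Alternative 1:** The cuts are C2–C3 and C1–C8a, the bonds made in lignan biosynthesis. Two different 4-hydroxycinnamate arms are held on a C2-symmetric chiral 1,3-diol (the enantiomer that delivers the drawn configuration of A1) in bis-cinnamate A2. Anodic oxidation should join the two carbons next to the ester carbonyls (C2–C3) inside a nine-membered dilactone. Ring A then adds through C8a to the quinone methide carbon C1 to give dihydronaphthalene A1. In its favour, the whole skeleton, ring B and two stereocentres arise in one step from simple acids, and on step count it is stronger than the chosen route. Against it: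
- The tether does not suppress the other phenoxy-radical coupling modes (side chain to ring carbon, side chain to oxygen).
- The C8 oxygen must be carried as a tosylate only to bias which ortho carbon of ring A attacks.
- A1 has a C3=C4 double bond, so C3 must be set later by reducing a conjugated trisubstituted alkene, where cis delivery of hydrogen threatens the 2,3-trans relationship.
- Tosylate removal and two ester reductions follow.

The chosen route is longer, but no stereocentre depends on an alkene reduction and the ring A regiochemistry is set by the aryne.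

**Alternative 2:** The cuts are C1–C2 and the bond from the C8 oxygen to C9. Acid converts hydroxy carbinol A4 into an ortho-quinone methide, which adds the tethered enol ether in a hetero-Diels–Alder reaction to give tricyclic acetal A3. In its favour, the C8 phenol is used constructively, ring C is already on C1 (so the regiochemistry on phenol 25 never arises), and C1 and C2 are set together in an ordered transition state. On C1 control it is as strong as or stronger than the chosen route. Against it:
- Two new stereocentres depend on the single C3 centre in a flexible tether.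
- The acetal must then be hydrolysed and reduced to free C9–OH and C8–OH.
- A4 is a linear construct that needs an enantioenriched C3 centre and a ring A substituted at both C4a and C8a, which is the same ortho-difunctionalisation problem solved in many more steps.

The chosen route is convergent and installs both ring A bonds in one step.

**Alternative 3:** The cuts are C1–C2 and C3–C4, followed by the C1–aryl bond. Irradiation of ortho-methylbenzaldehyde A6 gives a hydroxy-ortho-quinodimethane. A chiral Lewis acid made from Ti(OiPr)4 A8 (tetravalent titanium) and the tartrate-derived diol A9 (ligand enantiomer chosen for A5 as drawn) should guide its Diels–Alder reaction with dimethyl fumarate A7 to hydroxy diester A5. In its favour, it is the shortest plan: ring B and the trans C2/C3 diester arise in one catalytic step, and the C1 hydroxyl is ready for the same arylation used here. On step economy it is clearly stronger. Against it: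
- The absolute configuration depends on a chiral Lewis acid organising a photo-generated dienol and an acyclic diester.
- A6 is itself a pentasubstituted arene that needs a regioselective synthesis.
- The C1 cation would sit next to an ester-bearing carbon unless the esters are reduced and protected first.

The chosen route offers instead an absolute configuration taken from a crystalline, auxiliary-controlled cycloadduct and a ring A regiochemistry dictated by the substrate.

Key step: step 12

**Assumptions.**
- The Et2AlCl-promoted [2+2] of the di-(−)-menthyl ester is taken to give the (2S,3S)-cyclobutanone series. The target needs (2R,3R), so the (+)-menthyl ester is used. If the facial sense is the reverse, (−)-menthol is substituted in step 1 with no other change.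
- Compounds 1, 2, 4, 12 and 25 are taken as commercial.

## Route

Step 1
Reactants: 1 fumaric acid; 2 (+)-menthol (two equivalents, one per carboxyl group)
Product: 3 di-(+)-menthyl fumarate
Conditions: 2 (2.2 equiv), p-TsOH·H2O (cat.), toluene, reflux, Dean–Stark
Reagents that add atoms: (+)-menthol (the second equivalent of 2), CC(C)[C@H]1CC[C@H](C)C[C@@H]1O
Why: Two-fold Fischer esterification driven by azeotropic removal of water, in which each carboxyl group of 1 takes up one molecule of 2; the E alkene and the menthyl stereocentres are unaffected.

Step 2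
Reactants: 3 di-(+)-menthyl fumarate; 4 1,1-dimethoxyethene
Product: 5 di-(+)-menthyl (1R,2S)-3,3-dimethoxycyclobutane-1,2-dicarboxylate
Conditions: Et2AlCl (2 equiv), toluene, −78 °C; recrystallise
Reagents that add atoms: none
Why: Lewis acid-promoted stepwise [2+2] cycloaddition: the CH2 of 4 adds to the activated fumarate and the ester enolate closes on the dialkoxycarbenium ion. The E geometry gives the trans diester and the two menthyl groups shield the same face at both ends of the acceptor, which sets the future C2 and C3 as R,R.

Step 3
Reactants: 5 di-(+)-menthyl (1R,2S)-3,3-dimethoxycyclobutane-1,2-dicarboxylate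
Product: 6 [(1R,2R)-3,3-dimethoxycyclobutane-1,2-diyl]dimethanol
Conditions: LiAlH4, THF, 0 °C to rt
Reagents that add atoms: none
Why: Hydride reduction of both esters; the ketal and the two stereocentres are untouched and 2 is recovered.

Step 4
Reactants: 6 [(1R,2R)-3,3-dimethoxycyclobutane-1,2-diyl]dimethanol
Product: 7 (2R,3R)-2,3-bis(benzyloxymethyl)-1,1-dimethoxycyclobutane
Conditions: NaH, BnBr, Bu4NI (cat.), THF/DMF, 0 °C to rt
Reagents that add atoms: benzyl bromide, BrCc1ccccc1
Why: Williamson etherification of two primary alkoxides; the ketal is stable to base.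

Step 5
Reactants: 7 (2R,3R)-2,3-bis(benzyloxymethyl)-1,1-dimethoxycyclobutane
Product: 8 (2R,3R)-2,3-bis(benzyloxymethyl)cyclobutan-1-one
Conditions: 0.5 M aq. H2SO4, MeCN, rt
Reagents that add atoms: water, O
Why: Acid-catalysed ketal hydrolysis; benzyl ethers are stable, and mild aqueous acid avoids enolisation toward C2 and loss of benzyl alcohol.

Step 6
Reactants: 8 (2R,3R)-2,3-bis(benzyloxymethyl)cyclobutan-1-one
Product: 10 (2R,3R)-2,3-bis(benzyloxymethyl)-4-(phenylsulfanyl)cyclobutan-1-one (C4 epimers), via silyl enol ether 9 (not isolated)
Conditions: LiN(iPr)2, TMSCl, THF, −78 °C; then PhSCl, CH2Cl2, −78 °C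
Reagents that add atoms: benzenesulfenyl chloride, ClSc1ccccc1
Why: Kinetic deprotonation at the unsubstituted C4 methylene with in situ silylation gives the less substituted silyl enol ether 9 before the enolate can add to the electrophilic cyclobutanone. Electrophilic sulfenylation of 9 then places sulfur at C4 only; the C4 configuration is irrelevant.

Step 7
Reactants: 10 (2R,3R)-2,3-bis(benzyloxymethyl)-4-(phenylsulfanyl)cyclobutan-1-one
Product: 11 (2R,3R)-2,3-bis(benzyloxymethyl)-4-(phenylsulfonyl)cyclobutan-1-one (C4 epimers)
Conditions: DMDO (2.5 equiv, acetone), CH2Cl2, −20 to 0 °C; evaporate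
Reagents that add atoms: dimethyldioxirane, CC1(C)OO1
Why: Sulfide-to-sulfone oxidation by an electrophilic oxygen donor. A dioxirane does not add to the carbonyl group, so the Baeyer–Villiger reaction that peracids or H2O2 would cause on a cyclobutanone is avoided, and evaporation is the only work-up the base-sensitive β-keto sulfone needs.

Step 8
Reactants: 12 2,3-dihydroxy-4-methoxybenzaldehyde
Product: 13 2,3-bis(benzyloxy)-4-methoxybenzaldehyde
Conditions: BnBr, K2CO3, DMF, 60 °C
Reagents that add atoms: benzyl bromide, BrCc1ccccc1
Why: Williamson etherification of both phenols; benzyl ethers are chosen so that ring A is unmasked together with C9 and C10 in the last step.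

Step 9
Reactants: 13 2,3-bis(benzyloxy)-4-methoxybenzaldehyde
Product: 15 2,3-bis(benzyloxy)-4-methoxyphenol, via aryl formate 14 (not isolated)
Conditions: mCPBA, CH2Cl2, 0 °C to rt; then K2CO3 (cat.), MeOH, rt
Reagents that add atoms: 3-chloroperbenzoic acid, OOC(=O)c1cccc(Cl)c1
Why: Baeyer–Villiger oxidation of the electron-rich benzaldehyde with aryl migration (Dakin-type) gives formate 14, which is methanolysed to the phenol; the oxygen introduced here sits on the future C8a.

Step 10
Reactants: 15 2,3-bis(benzyloxy)-4-methoxyphenol
Product: 16 2,3-bis(benzyloxy)-6-bromo-4-methoxyphenol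
Conditions: NBS, iPr2NH (10 mol%), CH2Cl2, −78 to 0 °C
Reagents that add atoms: N-bromosuccinimide, BrN1C(=O)CCC1=O
Why: Amine-catalysed ortho-bromination of a phenol: the free hydroxyl is the strongest donor and its only open ortho position is the future C4a, whereas the competing C5 is ortho to the weaker methoxy donor.

Step 11
Reactants: 16 2,3-bis(benzyloxy)-6-bromo-4-methoxyphenol
Product: 19 2,3-bis(benzyloxy)-4-methoxy-6-(trimethylsilyl)phenyl trifluoromethanesulfonate, via aryl trimethylsilyl ether 17 (not isolated), via lithium 2-silylphenoxide 18 (not isolated)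
Conditions: HMDS, THF, 70 °C, then evaporate; n-BuLi, THF, −100 to −78 °C; Tf2O, −100 °C to rt
Reagents that add atoms: hexamethyldisilazane, C[Si](C)(C)N[Si](C)(C)C; trifluoromethanesulfonic anhydride, O=S(=O)(OS(=O)(=O)C(F)(F)F)C(F)(F)F
Why: O-silylation, bromine–lithium exchange and 1,3 silyl migration from oxygen to carbon (retro-Brook rearrangement) put silicon on the carbon that carried bromine. Triflation of phenoxide 18 gives the ortho-silylaryl triflate, the standard fluoride-triggered aryne precursor.

Step 12
Reactants: 11 (2R,3R)-2,3-bis(benzyloxymethyl)-4-(phenylsulfonyl)cyclobutan-1-one; 19 2,3-bis(benzyloxy)-4-methoxy-6-(trimethylsilyl)phenyl trifluoromethanesulfonate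
Product: 22 (2R,3R)-7,8-bis(benzyloxy)-2,3-bis(benzyloxymethyl)-6-methoxy-4-(phenylsulfonyl)-3,4-dihydronaphthalen-1(2H)-one (C4 epimers), via aryne 20 (not isolated), via bicyclic caesium alkoxide 21 (not isolated)
Conditions: CsF (3 equiv), 19 (1.4 equiv), MeCN, 60 °C
Reagents that add atoms: none
Why: Proposed new method: fluoride removes silicon from 19 and triflate leaves to give aryne 20, while CsF also deprotonates C4 of 11 between carbonyl and sulfonyl; the carbanion adds at C4a, the aryne terminus remote from the C8 benzyloxy group, because that oxygen polarises the strained triple bond and stabilises the developing aryl anion at the adjacent C8a. The C8a anion then adds to the neighbouring cyclobutanone carbonyl (4-exo-trig) to give the cis-fused alkoxide 21, which fragments across the former C1–C4 bond in a retro-aldol sense to the benzylic sulfonyl-stabilised carbanion, so C4–C4a and C1–C8a are formed and ring B arises by two-carbon expansion of the four-membered ring, not by a direct six-membered closure. The closest known reaction type is the acyl-alkylation of arynes by cyclic β-keto esters and β-keto sulfones of five-membered and larger rings; a four-membered substrate is untested, and the new element is alkoxide 21 with its two fused four-membered rings. Two points argue that 21 can form and open: a cyclobutanone carbonyl is unusually electrophilic because addition relieves angle strain, and the fragmentation releases the strain of both small rings. The sulfonyl group stabilises the C4 carbanion without requiring an endocyclic enolate double bond, which favours C-attack over O-attack on the aryne. No stereocentre of the target is created: C2 and C3 are spectators, C4 forms as a mixture that step 14 erases, and C2, now α to the ketone, is held trans to C3 by thermodynamics. The step needs regioselective addition to the unsymmetrical aryne, and the C8 benzyloxy group next to C8a secures it.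

Step 13
Reactants: 22 (2R,3R)-7,8-bis(benzyloxy)-2,3-bis(benzyloxymethyl)-6-methoxy-4-(phenylsulfonyl)-3,4-dihydronaphthalen-1(2H)-one
Product: 23 (2R,3R)-7,8-bis(benzyloxy)-2,3-bis(benzyloxymethyl)-6-methoxy-4-(phenylsulfonyl)-1,2,3,4-tetrahydronaphthalen-1-ol (C1 and C4 epimers)
Conditions: NaBH4, THF/MeOH, 0 °C
Reagents that add atoms: none
Why: Hydride reduction of the aryl ketone; the C1 configuration does not matter because C1 is ionised in step 15, and cold, mild conditions avoid β-elimination of the C9 benzyloxy group.

Step 14
Reactants: 23 (2R,3R)-7,8-bis(benzyloxy)-2,3-bis(benzyloxymethyl)-6-methoxy-4-(phenylsulfonyl)-1,2,3,4-tetrahydronaphthalen-1-ol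
Product: 24 (2R,3R)-7,8-bis(benzyloxy)-2,3-bis(benzyloxymethyl)-6-methoxy-1,2,3,4-tetrahydronaphthalen-1-ol (C1 epimers)
Conditions: Mg turnings, MeOH/THF, 50 °C
Reagents that add atoms: none
Why: Reductive desulfonylation by electron transfer from Mg: the sulfone radical anion cleaves at the benzylic C4–S bond and C4 is protonated by MeOH; benzyl ethers and the benzylic alcohol are not reduced.

Step 15
Reactants: 24 (2R,3R)-7,8-bis(benzyloxy)-2,3-bis(benzyloxymethyl)-6-methoxy-1,2,3,4-tetrahydronaphthalen-1-ol; 25 2-methoxyphenol
Product: 26 4-[(1S,2R,3R)-7,8-bis(benzyloxy)-2,3-bis(benzyloxymethyl)-6-methoxy-1,2,3,4-tetrahydronaphthalen-1-yl]-2-methoxyphenol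
Conditions: 25 (5 equiv), BF3·OEt2 (0.3 equiv), CH2Cl2, −40 to 0 °C
Reagents that add atoms: none
Why: Friedel–Crafts alkylation through the C1 cation, which is stabilised by the para C6 methoxy and ortho C8 benzyloxy groups, so both alcohol epimers converge. Phenol 25 reacts para to its hydroxyl, the stronger donor, and approaches anti to the C2 benzyloxymethyl group, which sets C1 as S with the aryl trans to C2 (the known trans preference of 2-substituted tetralin-1-yl cations).

Step 16
Reactants: 26 4-[(1S,2R,3R)-7,8-bis(benzyloxy)-2,3-bis(benzyloxymethyl)-6-methoxy-1,2,3,4-tetrahydronaphthalen-1-yl]-2-methoxyphenol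
Product: 27 (1S,2R,3R)-1-(4-hydroxy-3-methoxyphenyl)-2,3-bis(hydroxymethyl)-6-methoxy-1,2,3,4-tetrahydronaphthalene-7,8-diol
Conditions: H2 (1 atm), 10% Pd/C, EtOAc/MeOH, rt; work up under argon
Reagents that add atoms: none
Why: Hydrogenolysis of the two aryl and two alkyl benzyl ethers; the C1–aryl bond and the three stereocentres are untouched, and the neutral reducing medium protects the catechol.

## Compound list

1 | fumaric acid | OC(=O)/C=C/C(=O)O | starting material
2 | (+)-menthol, (1S,2R,5S)-5-methyl-2-(propan-2-yl)cyclohexan-1-ol | CC(C)[C@H]1CC[C@H](C)C[C@@H]1O | starting material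
3 | di-(+)-menthyl fumarate | CC(C)[C@H]1CC[C@H](C)C[C@@H]1OC(=O)/C=C/C(=O)O[C@H]1C[C@@H](C)CC[C@@H]1C(C)C | intermediate
4 | 1,1-dimethoxyethene | C=C(OC)OC | starting material
5 | di-(+)-menthyl (1R,2S)-3,3-dimethoxycyclobutane-1,2-dicarboxylate | COC1(OC)C[C@@H](C(=O)O[C@H]2C[C@@H](C)CC[C@@H]2C(C)C)[C@@H]1C(=O)O[C@H]1C[C@@H](C)CC[C@@H]1C(C)C | intermediate
6 | [(1R,2R)-3,3-dimethoxycyclobutane-1,2-diyl]dimethanol | COC1(OC)C[C@@H](CO)[C@@H]1CO | intermediate
7 | (2R,3R)-2,3-bis(benzyloxymethyl)-1,1-dimethoxycyclobutane | COC1(OC)C[C@@H](COCc2ccccc2)[C@@H]1COCc1ccccc1 | intermediate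
8 | (2R,3R)-2,3-bis(benzyloxymethyl)cyclobutan-1-one | O=C1C[C@@H](COCc2ccccc2)[C@@H]1COCc1ccccc1 | intermediate
9 | (3R,4R)-3,4-bis(benzyloxymethyl)-1-(trimethylsilyloxy)cyclobut-1-ene | C[Si](C)(C)OC1=C[C@@H](COCc2ccccc2)[C@@H]1COCc1ccccc1 | intermediate
10 | (2R,3R)-2,3-bis(benzyloxymethyl)-4-(phenylsulfanyl)cyclobutan-1-one, C4 epimers | O=C1C(Sc2ccccc2)[C@@H](COCc2ccccc2)[C@@H]1COCc1ccccc1 | intermediate
11 | (2R,3R)-2,3-bis(benzyloxymethyl)-4-(phenylsulfonyl)cyclobutan-1-one, C4 epimers | O=C1C(S(=O)(=O)c2ccccc2)[C@@H](COCc2ccccc2)[C@@H]1COCc1ccccc1 | intermediate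
12 | 2,3-dihydroxy-4-methoxybenzaldehyde | COc1ccc(C=O)c(O)c1O | starting material
13 | 2,3-bis(benzyloxy)-4-methoxybenzaldehyde | COc1ccc(C=O)c(OCc2ccccc2)c1OCc1ccccc1 | intermediate
14 | 2,3-bis(benzyloxy)-4-methoxyphenyl formate | COc1ccc(OC=O)c(OCc2ccccc2)c1OCc1ccccc1 | intermediate
15 | 2,3-bis(benzyloxy)-4-methoxyphenol | COc1ccc(O)c(OCc2ccccc2)c1OCc1ccccc1 | intermediate
16 | 2,3-bis(benzyloxy)-6-bromo-4-methoxyphenol | COc1cc(Br)c(O)c(OCc2ccccc2)c1OCc1ccccc1 | intermediate
17 | [2,3-bis(benzyloxy)-6-bromo-4-methoxyphenoxy]trimethylsilane | COc1cc(Br)c(O[Si](C)(C)C)c(OCc2ccccc2)c1OCc1ccccc1 | intermediate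
18 | lithium 2,3-bis(benzyloxy)-4-methoxy-6-(trimethylsilyl)phenoxide | [Li+].[O-]c1c([Si](C)(C)C)cc(OC)c(OCc2ccccc2)c1OCc1ccccc1 | intermediate
19 | 2,3-bis(benzyloxy)-4-methoxy-6-(trimethylsilyl)phenyl trifluoromethanesulfonate | COc1cc([Si](C)(C)C)c(OS(=O)(=O)C(F)(F)F)c(OCc2ccccc2)c1OCc1ccccc1 | intermediate
20 | 3,4-bis(benzyloxy)-5-methoxybenzyne (aryne spanning C4a and C8a) | COC1=CC#CC(OCc2ccccc2)=C1OCc1ccccc1 | intermediate
21 | caesium alkoxide of the cis-fused benzocyclobutene–cyclobutane adduct (O on C1, sulfonyl on C4, C1–C4 bond still intact) | [Cs+].[O-]C12c3c(cc(OC)c(OCc4ccccc4)c3OCc3ccccc3)C1(S(=O)(=O)c1ccccc1)[C@@H](COCc1ccccc1)[C@@H]2COCc1ccccc1 | intermediate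
22 | (2R,3R)-7,8-bis(benzyloxy)-2,3-bis(benzyloxymethyl)-6-methoxy-4-(phenylsulfonyl)-3,4-dihydronaphthalen-1(2H)-one, C4 epimers | O=C1c2c(cc(OC)c(OCc3ccccc3)c2OCc2ccccc2)C(S(=O)(=O)c2ccccc2)[C@@H](COCc2ccccc2)[C@@H]1COCc1ccccc1 | intermediate
23 | (2R,3R)-7,8-bis(benzyloxy)-2,3-bis(benzyloxymethyl)-6-methoxy-4-(phenylsulfonyl)-1,2,3,4-tetrahydronaphthalen-1-ol, C1 and C4 epimers | OC1c2c(cc(OC)c(OCc3ccccc3)c2OCc2ccccc2)C(S(=O)(=O)c2ccccc2)[C@@H](COCc2ccccc2)[C@@H]1COCc1ccccc1 | intermediate
24 | (2R,3R)-7,8-bis(benzyloxy)-2,3-bis(benzyloxymethyl)-6-methoxy-1,2,3,4-tetrahydronaphthalen-1-ol, C1 epimers | OC1c2c(cc(OC)c(OCc3ccccc3)c2OCc2ccccc2)C[C@@H](COCc2ccccc2)[C@@H]1COCc1ccccc1 | intermediate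
25 | 2-methoxyphenol | COc1ccccc1O | starting material
26 | 4-[(1S,2R,3R)-7,8-bis(benzyloxy)-2,3-bis(benzyloxymethyl)-6-methoxy-1,2,3,4-tetrahydronaphthalen-1-yl]-2-methoxyphenol | COc1cc([C@H]2c3c(cc(OC)c(OCc4ccccc4)c3OCc3ccccc3)C[C@@H](COCc3ccccc3)[C@@H]2COCc2ccccc2)ccc1O | intermediate
27 | (1S,2R,3R)-1-(4-hydroxy-3-methoxyphenyl)-2,3-bis(hydroxymethyl)-6-methoxy-1,2,3,4-tetrahydronaphthalene-7,8-diol | COc1cc([C@H]2c3c(cc(OC)c(O)c3O)C[C@@H](CO)[C@@H]2CO)ccc1O | target

## Step count and risk

Total: 16 steps. Longest linear sequence: 12 steps (steps 1–7, then 12–16). The aryne precursor arm is 4 steps (8–11).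

**Step 12 (key step, proposed new method).** The likeliest failures are:
- protonation of the C8a aryl anion before it closes, which would leave plain α-arylation of the β-keto sulfone;
- fluoride- or water-induced retro-Claisen opening of the strained β-keto sulfone before it meets the aryne;
- O-arylation of the ambident anion;
- failure of the doubly strained alkoxide to form at all;
- β-elimination of the C9 benzyloxy group from the product, which is a β-alkoxy ketone held under basic conditions.

Fallback, from 11 and returning at 22: the four-membered ring is opened first and ring B is then closed through a six-membered transition state. NaOMe in MeOH at 0 °C cleaves the C1–C4 bond of 11 by retro-Claisen reaction to give the ester sulfone methyl (2R,3R)-2,3-bis(benzyloxymethyl)-4-(phenylsulfonyl)butanoate F1. Its C4 sulfonyl carbanion (LiN(iPr)2, THF, −78 °C) is combined with 19 and CsF with 18-crown-6 in THF. The carbanion adds to aryne 20 at C4a, and the C8a anion closes on the ester in a Dieckmann-type acylation (6-exo-trig) with loss of methoxide to give 22. Both events, addition of a sulfonyl carbanion to an aryne and capture of the aryl anion by a pendant ester to give a six-membered ketone, belong to documented aryne annulation chemistry.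

**Step 15.** Three things may go wrong: attack through the position of 25 para to its methoxy group or ortho to its hydroxyl, because both oxygen substituents activate the ring; capture of the C1 cation by the oxygen of the C10 benzyl ether with loss of benzyl; and eroded facial selectivity because the peri C8 benzyloxy group distorts the cation. Fallback, from 24 and returning at 27: 2-bromo-6-methoxyphenol is used as the nucleophile under the same acid catalysis. Both positions ortho to its hydroxyl are blocked and the position para to its methoxy group is hindered by bromine, so only the carbon para to the hydroxyl is open. This gives 2-bromo-4-[(1S,2R,3R)-7,8-bis(benzyloxy)-2,3-bis(benzyloxymethyl)-6-methoxy-1,2,3,4-tetrahydronaphthalen-1-yl]-6-methoxyphenol F2. Hydrogenolysis over Pd/C with Et3N then removes the four benzyl groups and the bromine together to give 27.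

**Step 6.** Enolisation toward C2 with β-elimination of benzyloxide, aldol self-condensation of the electrophilic cyclobutanone, or double sulfenylation may intervene. Fallback, from 8 and returning at 10: condensation with 1,1-dimethylhydrazine gives (2S,3R)-2,3-bis(benzyloxymethyl)cyclobutanone N,N-dimethylhydrazone F3 (the spatial arrangement of 8; only the descriptor at C2 changes, because C=N ranks below CH2O). Its azaenolate (LiN(iPr)2, THF, −78 °C) forms at the less substituted α-carbon without a free ketone present and is sulfenylated with PhSSPh to give (2S,3R)-2,3-bis(benzyloxymethyl)-4-(phenylsulfanyl)cyclobutanone N,N-dimethylhydrazone F4. CuCl2 in aqueous THF then hydrolyses F4 to 10.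

**Step 10.** Bromination at C5 (ortho to the methoxy group) instead of the future C4a, or oxidation of the electron-rich para-methoxyphenol to a quinone, may compete. Fallback, from 15 and returning at 19: iPrNCO with Et3N gives 2,3-bis(benzyloxy)-4-methoxyphenyl N-isopropylcarbamate F5. N-silylation (TMSOTf, TMEDA), carbamate-directed ortho-lithiation (n-BuLi, −78 °C) and TMSCl give 2,3-bis(benzyloxy)-4-methoxy-6-(trimethylsilyl)phenyl N-isopropylcarbamate F6. DBU with Et2NH cleaves the carbamate, and PhNTf2 triflates the phenoxide to give 19 without any electrophilic halogenation.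

## Further compounds

F1 | step 12 | methyl (2R,3R)-2,3-bis(benzyloxymethyl)-4-(phenylsulfonyl)butanoate | COC(=O)[C@@H](COCc1ccccc1)[C@H](COCc1ccccc1)CS(=O)(=O)c1ccccc1
F2 | step 15 | 2-bromo-4-[(1S,2R,3R)-7,8-bis(benzyloxy)-2,3-bis(benzyloxymethyl)-6-methoxy-1,2,3,4-tetrahydronaphthalen-1-yl]-6-methoxyphenol | COc1cc([C@H]2c3c(cc(OC)c(OCc4ccccc4)c3OCc3ccccc3)C[C@@H](COCc3ccccc3)[C@@H]2COCc2ccccc2)cc(Br)c1O
F3 | step 6 | (2S,3R)-2,3-bis(benzyloxymethyl)cyclobutanone N,N-dimethylhydrazone | CN(C)N=C1C[C@@H](COCc2ccccc2)[C@@H]1COCc1ccccc1
F4 | step 6 | (2S,3R)-2,3-bis(benzyloxymethyl)-4-(phenylsulfanyl)cyclobutanone N,N-dimethylhydrazone, C4 epimers | CN(C)N=C1C(Sc2ccccc2)[C@@H](COCc2ccccc2)[C@@H]1COCc1ccccc1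
F5 | step 10 | 2,3-bis(benzyloxy)-4-methoxyphenyl N-isopropylcarbamate | COc1ccc(OC(=O)NC(C)C)c(OCc2ccccc2)c1OCc1ccccc1
F6 | step 10 | 2,3-bis(benzyloxy)-4-methoxy-6-(trimethylsilyl)phenyl N-isopropylcarbamate | COc1cc([Si](C)(C)C)c(OC(=O)NC(C)C)c(OCc2ccccc2)c1OCc1ccccc1
A1 | alternative 1 | tethered trans-1-aryl-1,2-dihydronaphthalene-2,3-dicarboxylate (nine-membered dilactone), C8 oxygen as tosylate | COc1cc([C@H]2c3c(cc(OC)c(O)c3OS(=O)(=O)c3ccc(C)cc3)C=C(C(=O)OC(C)CC(C)O5)[C@@H]2C5=O)ccc1O
A2 | alternative 1 | anti-pentane-2,4-diyl mixed diester of 4-hydroxy-3-methoxycinnamic acid and 4-hydroxy-3-methoxy-5-(tosyloxy)cinnamic acid (configuration of the diol tether not encoded in the SMILES of A1 or A2) | COc1cc(/C=C/C(=O)OC(C)CC(C)OC(=O)/C=C/c2cc(OC)c(O)c(OS(=O)(=O)c3ccc(C)cc3)c2)ccc1O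
A3 | alternative 2 | tricyclic methyl acetal with the C8 oxygen bonded to C9 of the all-trans tetralin, acetal epimers | COc1cc([C@H]2c3c(cc(OC)c(OCc4ccccc4)c3O5)C[C@@H](COCc3ccccc3)[C@@H]2C5OC)ccc1OCc1ccccc1
A4 | alternative 2 | hydroxy carbinol with free C8 phenol, C1 diaryl carbinol and a C4–C3–C2=C9 enol ether chain on C4a | COc1cc(C(O)c2c(C[C@@H](COCc3ccccc3)C=COC)cc(OC)c(OCc3ccccc3)c2O)ccc1OCc1ccccc1
A5 | alternative 3 | dimethyl 1-hydroxy-6-methoxy-7,8-(diphenylmethylenedioxy)tetralin-2,3-dicarboxylate, esters trans, hydroxyl cis to the C2 ester | O[C@@H]1c2c(cc(OC)c3OC(c4ccccc4)(c4ccccc4)Oc23)C[C@@H](C(=O)OC)[C@@H]1C(=O)OC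
A6 | alternative 3 | 7-methoxy-5-methyl-2,2-diphenyl-1,3-benzodioxole-4-carbaldehyde | O=Cc1c(C)cc(OC)c2OC(c3ccccc3)(c3ccccc3)Oc12
A7 | alternative 3 | dimethyl fumarate | COC(=O)/C=C/C(=O)OC
A8 | alternative 3 | titanium tetraisopropoxide, Ti(OiPr)4 | CC(C)O[Ti](OC(C)C)(OC(C)C)OC(C)C
A9 | alternative 3 | trans-2,2-dimethyl-α,α,α′,α′-tetraphenyl-1,3-dioxolane-4,5-dimethanol (tartrate-derived diol ligand; its configuration is not encoded in the SMILES) | CC1(C)OC(C(O)(c2ccccc2)c2ccccc2)C(C(O)(c2ccccc2)c2ccccc2)O1
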